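**Retrosynthetic overview**
- Target ⇐ double O‑demethylation of its dimethyl ether. All four benzene rings are bought; the only ring formed is the 18‑membered macrocycle.
- Macrocycle ⇐ the C–D ethylene bridge, closed last by intramolecular hydroboration/B‑alkyl Suzuki coupling (ring‑D styrene onto ring‑C bromide).
- Ring D ⇐ Chan–Lam O‑arylation of the ring‑A phenol.
- Key step: ring A and the A–B bridge ⇐ one‑pot Friedel–Crafts acylation of symmetric 1,4‑dimethoxybenzene with the B–C arylacetic acid, chelation‑directed cleavage of the one ortho OMe, and ionic hydrogenation of the ketone.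
- B–O–C ether ⇐ iodide‑selective Ullmann coupling. Order: B–O–C ether, then ring A with bridge 1, then A–O–D ether, then macrocycle at bridge 2.

Assumption: the target SMILES has no stereocentre and no configurationally fixed stereo element, so it is treated as achiral and no stereocontrol is needed.

**Route**

Step 1
Reactants: 1 3‑hydroxy‑4‑methoxyphenylacetic acid (homoisovanillic acid); 2 1‑bromo‑4‑iodobenzene (1.5 equiv)
Product: 3 [3‑(4‑bromophenoxy)‑4‑methoxyphenyl]acetic acid
Conditions: CuI (10 mol%), picolinic acid (20 mol%), K3PO4 (3.5 equiv), DMSO, 85 °C; aq HCl work‑up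
Reagents that add atoms: none
Why: Ullmann diaryl ether synthesis; Cu(I) reacts at C–I much faster than at C–Br, so the bromide survives as the later Suzuki handle, and the carboxylate is a spectator as in classical Ullmann condensations of halobenzoates.

Step 2
Reactants: 3 [3‑(4‑bromophenoxy)‑4‑methoxyphenyl]acetic acid; 4 1,4‑dimethoxybenzene (2 equiv)
Product: 8 2‑{2‑[3‑(4‑bromophenoxy)‑4‑methoxyphenyl]ethyl}‑4‑methoxyphenol, via acid chloride 5 (not isolated), via dimethoxy ketone 6 (not isolated), via hydroxy ketone 7 (not isolated)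
Conditions: (COCl)2, cat. DMF, CH2Cl2, 0 °C→rt; then 4, AlCl3 (3 equiv), CH2Cl2, 0 °C→rt; then Et3SiH (4 equiv), TFA, 0 °C→rt
Reagents that add atoms: none
Why: Friedel–Crafts acylation of 1,4‑dimethoxybenzene (four equivalent C–H, so one regioisomer) puts the ketone ortho to only one OMe, AlCl3 chelated between C=O and that OMe cleaves it selectively (chelation‑directed demethylation) and so differentiates the two hydroquinone oxygens, and ionic hydrogenation (Et3SiH/TFA) of the activated o‑hydroxyaryl ketone then gives the CH2CH2 bridge in the same pot; no stereocentre is formed.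

Step 3
Reactants: 8 2‑{2‑[3‑(4‑bromophenoxy)‑4‑methoxyphenyl]ethyl}‑4‑methoxyphenol; 9 (3‑ethenylphenyl)boronic acid (2.5 equiv)
Product: 10 2‑(4‑bromophenoxy)‑4‑{2‑[2‑(3‑ethenylphenoxy)‑5‑methoxyphenyl]ethyl}‑1‑methoxybenzene
Conditions: Cu(OAc)2 (1 equiv, re‑formed by O2), pyridine (5 equiv), 4 Å MS, CH2Cl2, O2 balloon, rt
Reagents that add atoms: none
Why: Chan–Lam–Evans oxidative Cu(II) O‑arylation of an electron‑rich phenol at room temperature, conditions under which the aryl bromide and the styrene are inert.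

Step 4
Reactants: 10 2‑(4‑bromophenoxy)‑4‑{2‑[2‑(3‑ethenylphenoxy)‑5‑methoxyphenyl]ethyl}‑1‑methoxybenzene
Product: 12 dihydroptychantol A dimethyl ether, via alkylborane 11 (not isolated)
Conditions: 9‑BBN (1.5 equiv), THF, 0 °C→rt; then slow addition to Pd(dppf)Cl2 (10 mol%), AsPh3 (10 mol%), Cs2CO3 (3 equiv), DMF/THF/H2O, 65 °C, 2 mM
Reagents that add atoms: none
Why: anti‑Markovnikov hydroboration of the styrene with 9‑BBN followed by intramolecular B‑alkyl Suzuki–Miyaura coupling under high dilution closes the 18‑membered ring and delivers the saturated ArCH2CH2Ar bridge directly, with no later hydrogenation.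

Step 5
Reactants: 12 dihydroptychantol A dimethyl ether
Product: 13 dihydroptychantol A
Conditions: BBr3 (6 equiv), CH2Cl2, −78 °C→rt; then H2O
Reagents that add atoms: none
Why: Lewis‑acid O‑demethylation of both aryl methyl ethers with BBr3, which leaves the two diaryl ethers intact; this is the standard endgame for bis(bibenzyl)s.

**Compound list**

1 | 3‑hydroxy‑4‑methoxyphenylacetic acid (homoisovanillic acid) | COc1ccc(CC(=O)O)cc1O | starting material
2 | 1‑bromo‑4‑iodobenzene | Brc1ccc(I)cc1 | starting material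
3 | [3‑(4‑bromophenoxy)‑4‑methoxyphenyl]acetic acid | COc1ccc(CC(=O)O)cc1Oc1ccc(Br)cc1 | intermediate
4 | 1,4‑dimethoxybenzene | COc1ccc(OC)cc1 | starting material
5 | [3‑(4‑bromophenoxy)‑4‑methoxyphenyl]acetyl chloride | COc1ccc(CC(=O)Cl)cc1Oc1ccc(Br)cc1 | intermediate
6 | 2‑[3‑(4‑bromophenoxy)‑4‑methoxyphenyl]‑1‑(2,5‑dimethoxyphenyl)ethan‑1‑one | COc1ccc(OC)c(c1)C(=O)Cc1ccc(OC)c(c1)Oc1ccc(Br)cc1 | intermediate
7 | 2‑[3‑(4‑bromophenoxy)‑4‑methoxyphenyl]‑1‑(2‑hydroxy‑5‑methoxyphenyl)ethan‑1‑one | COc1ccc(O)c(c1)C(=O)Cc1ccc(OC)c(c1)Oc1ccc(Br)cc1 | intermediate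
8 | 2‑{2‑[3‑(4‑bromophenoxy)‑4‑methoxyphenyl]ethyl}‑4‑methoxyphenol | COc1ccc(O)c(c1)CCc1ccc(OC)c(c1)Oc1ccc(Br)cc1 | intermediate
9 | (3‑ethenylphenyl)boronic acid | OB(O)c1cccc(C=C)c1 | starting material
10 | 2‑(4‑bromophenoxy)‑4‑{2‑[2‑(3‑ethenylphenoxy)‑5‑methoxyphenyl]ethyl}‑1‑methoxybenzene | COc1ccc(Oc2cccc(C=C)c2)c(c1)CCc1ccc(OC)c(c1)Oc1ccc(Br)cc1 | intermediate
11 | B‑alkyl‑9‑BBN adduct of 10 (boron on the terminal carbon of the former vinyl group) | COc1ccc(Oc2cccc(CCB3C4CCCC3CCC4)c2)c(c1)CCc1ccc(OC)c(c1)Oc1ccc(Br)cc1 | intermediate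
12 | dihydroptychantol A dimethyl ether (18‑membered macrocycle; OMe on ring A para to the ring‑D ether oxygen, OMe on ring B ortho to the ring‑C ether oxygen) | COc1ccc2c(c1)CCc1ccc(OC)c(c1)Oc1ccc(cc1)CCc1cccc(c1)O2 | intermediate
13 | dihydroptychantol A | Oc1ccc2c(c1)CCc1ccc(O)c(c1)Oc1ccc(cc1)CCc1cccc(c1)O2 | target

**Step count and risks**

Total step count: 5. Longest linear sequence: 5 (1 → 3 → 8 → 10 → 12 → 13).

Three steps most likely to fail:

Step 2 (one‑pot acylation, demethylation and reduction). The risks are self‑acylation of the electron‑rich acid chloride, partial cleavage of the ring‑B methyl ether by AlCl3, and trapping of the benzylic cation by excess 4 instead of by the silane. The fallback sets out from 3. Esterification with 4‑methoxyphenol (EDC, DMAP, CH2Cl2) gives 4‑methoxyphenyl [3‑(4‑bromophenoxy)‑4‑methoxyphenyl]acetate F1. Fries rearrangement of this ester (TiCl4, 1,2‑dichloroethane, 80 °C) can only deliver the acyl group ortho to the phenol oxygen because the para position is blocked, and it gives hydroxy ketone 7, where the route is rejoined. Compound 7 is then isolated and reduced to 8 in a separate flask with Et3SiH/TFA.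

Step 4 (macrocyclisation). The risks are oligomerisation and protodeboronation of the alkylborane before the slow transannular coupling. The fallback sets out from 10. Stille vinylation of the aryl bromide (tributyl(vinyl)stannane, Pd(PPh3)4, toluene, 100 °C) gives 2‑(4‑ethenylphenoxy)‑4‑{2‑[2‑(3‑ethenylphenoxy)‑5‑methoxyphenyl]ethyl}‑1‑methoxybenzene F2. Ring‑closing metathesis (Grubbs II, toluene, 80 °C, 2 mM) gives the macrocyclic stilbene F3 (Z isomer drawn; either isomer serves). Hydrogenation (H2, Pd/C, EtOAc) returns to the route at 12.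

Step 3 (Chan–Lam coupling). The risks are the ortho‑alkyl hindrance of the phenol and consumption of the boronic acid by homocoupling or protodeboronation. The fallback sets out from 8. Ullmann coupling with 3‑iodobenzaldehyde (CuI, picolinic acid, K3PO4, DMSO, 80 °C, iodide‑selective over the ring‑C bromide) gives 3‑(2‑{2‑[3‑(4‑bromophenoxy)‑4‑methoxyphenyl]ethyl}‑4‑methoxyphenoxy)benzaldehyde F4. Wittig methylenation (Ph3P=CH2 from MePPh3Br/KOtBu, THF, 0 °C) returns to the route at 10.

**Further compounds**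

F1 | step 2 | 4‑methoxyphenyl [3‑(4‑bromophenoxy)‑4‑methoxyphenyl]acetate | COc1ccc(OC(=O)Cc2ccc(OC)c(Oc3ccc(Br)cc3)c2)cc1
F2 | step 4 | 2‑(4‑ethenylphenoxy)‑4‑{2‑[2‑(3‑ethenylphenoxy)‑5‑methoxyphenyl]ethyl}‑1‑methoxybenzene | COc1ccc(Oc2cccc(C=C)c2)c(c1)CCc1ccc(OC)c(c1)Oc1ccc(C=C)cc1
F3 | step 4 | macrocyclic (Z)‑stilbene, the C–D didehydro analogue of 12 | COc1ccc2c(c1)CCc1ccc(OC)c(c1)Oc1ccc(cc1)/C=C\c1cccc(c1)O2
F4 | step 3 | 3‑(2‑{2‑[3‑(4‑bromophenoxy)‑4‑methoxyphenyl]ethyl}‑4‑methoxyphenoxy)benzaldehyde | COc1ccc(Oc2cccc(C=O)c2)c(c1)CCc1ccc(OC)c(c1)Oc1ccc(Br)cc1
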